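**Plan**

- Target: 7-hydroxy-5,6,8,3',4'-pentamethoxyflavone. The retrosynthesis first cuts the C8–OMe bond (back to C8–Br, then C8–H) with the 7-hydroxyl masked as a benzyl ether.
- It then cuts O1–C8a, C4a–C4 and O1–C2 together, opening the pyranone (ring C) to an alkoxy-substituted ring-A aryne and an arylpropiolic acid that carries ring B.
- Enabling feature: O1 on C8a and the C4 carbonyl on C4a are ortho neighbours on ring A, and C4a lies next to the C5 methoxy group. That group polarises an aryne across C4a–C8a so that oxygen enters at C8a and the acyl carbon at C4a.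
- Forward: ring A starts as a commercial dimethoxyphenol and becomes an o-silylaryl triflate (steps 1–5); ring B arrives on an arylalkyne that is carboxylated (step 6); ring C closes in the aryne cascade (step 7); the C8 methoxy group goes in last (steps 8–10).
- Stereochemistry: the target has no stereocentre and no stereogenic double bond, so only regiochemistry has to be controlled.

Key step: step 7

Remark: flavone numbering (O1, C2–C4, C4a, C5–C8, C8a; primed locants for ring B) is used for all chromone compounds.

**Route**

Step 1
Reactants: 1 2,3-dimethoxyphenol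
Product: 2 2,3-dimethoxy-1,4-benzoquinone
Conditions: (KSO3)2NO (2.2 equiv), KH2PO4, H2O–acetone, 0 °C to rt
Reagents that add atoms: potassium nitrosodisulfonate (Fremy's salt), [K+].[K+].[O]N(S(=O)(=O)[O-])S(=O)(=O)[O-]
Why: Teuber oxidation, in which one nitroxyl radical removes the phenolic hydrogen and a second couples at the unsubstituted para carbon, after which loss of imidodisulfonate should give the para-quinone.

Step 2
Reactants: 2 2,3-dimethoxy-1,4-benzoquinone
Product: 3 2,3-dimethoxybenzene-1,4-diol
Conditions: Na2S2O4, H2O–EtOAc, rt, under N2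
Reagents that add atoms: none
Why: Two-electron quinone reduction by dithionite should give the symmetric hydroquinone, which is kept under nitrogen and used directly.

Step 3
Reactants: 3 2,3-dimethoxybenzene-1,4-diol; 4 benzyl bromide
Product: 5 4-(benzyloxy)-2,3-dimethoxyphenol
Conditions: 4 (0.9 equiv), K2CO3 (1.0 equiv), degassed acetone, reflux, N2
Reagents that add atoms: none
Why: Williamson ether synthesis on a diol whose two hydroxyls are equivalent by symmetry, so mono-alkylation can give only one product, and the limiting bromide keeps the separable dibenzyl ether low while unreacted 3 is recycled.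

Step 4
Reactants: 5 4-(benzyloxy)-2,3-dimethoxyphenol
Product: 6 4-(benzyloxy)-6-bromo-2,3-dimethoxyphenol
Conditions: NBS (1.0 equiv), i-Pr2NH (10 mol %), CH2Cl2, −40 to 0 °C, dark
Reagents that add atoms: N-bromosuccinimide, O=C1CCC(=O)N1Br
Why: Amine-mediated ortho-bromination of a phenol (electrophilic aromatic substitution) should place bromine at C6, the only free position ortho to the hydroxyl, because the free OH activates more strongly than the benzyloxy group and the hydrogen-bonded N-bromoamine delivers bromine next to it, while low temperature and exact stoichiometry limit oxidation of the hydroquinone monoether.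

Step 5
Reactants: 6 4-(benzyloxy)-6-bromo-2,3-dimethoxyphenol
Product: 9 4-(benzyloxy)-2,3-dimethoxy-6-(trimethylsilyl)phenyl trifluoromethanesulfonate, via trimethylsilyl ether 7 (not isolated), via lithium silylphenoxide 8 (not isolated)
Conditions: HMDS, THF, 70 °C, then evaporation; n-BuLi, THF, −100 to −80 °C; Tf2O, −100 °C to rt
Reagents that add atoms: hexamethyldisilazane, C[Si](C)(C)N[Si](C)(C)C; trifluoromethanesulfonic anhydride, O=S(=O)(OS(=O)(=O)C(F)(F)F)C(F)(F)F
Why: This is the standard one-pot route to o-silylaryl triflates, namely O-silylation, bromine–lithium exchange on 7, retro-Brook 1,3-shift of silicon from oxygen to the lithiated carbon to give 8 and O-triflation, with the exchange at −100 °C far faster than any attack of n-BuLi on the benzyl ether.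

Step 6
Reactants: 10 4-ethynyl-1,2-dimethoxybenzene
Product: 12 3-(3,4-dimethoxyphenyl)propiolic acid, via lithium acetylide 11 (not isolated)
Conditions: n-BuLi, THF, −78 °C; CO2 (g), −78 °C to rt; 1 M HCl
Reagents that add atoms: carbon dioxide, O=C=O
Why: Deprotonation of the terminal alkyne and carboxylation of the alkynyllithium with CO2 is a standard preparation of arylpropiolic acids and touches nothing else in the molecule.

Step 7
Reactants: 9 4-(benzyloxy)-2,3-dimethoxy-6-(trimethylsilyl)phenyl trifluoromethanesulfonate; 12 3-(3,4-dimethoxyphenyl)propiolic acid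
Product: 15 7-(benzyloxy)-5,6,3',4'-tetramethoxyflavone, via aryne 13 (not isolated), via ynone phenoxide 14 (not isolated)
Conditions: CsF (4 equiv), 9 (1.5 equiv), THF, 125 °C, sealed tube
Reagents that add atoms: none
Why: Fluoride removes the silyl group of 9 and triflate leaves to give aryne 13; the carboxylate of 12 adds through oxygen to the aryne carbon that becomes C8a, the aryl anion thus placed at C4a attacks the adjacent ester carbonyl to form a four-membered alkoxide, and opening of that ring moves the acyl group onto carbon and leaves ynone phenoxide 14. The phenoxide then adds to the ynone in a 6-endo-dig oxa-Michael closure that forms O1–C2 and ring C, and the resulting C3 anion is protonated in the medium. The closest known reaction type is the fluoride-triggered insertion of arynes into the C–O bond of carboxylic acids to give o-hydroxyaryl ketones, which with alkynoic acids runs on to chromones. No stereocentre is formed. The step needs one regiochemical outcome, oxygen at C8a and acyl at C4a, and the C5 methoxy group beside the aryne secures it: its inductive pull distorts the triple bond so that the nucleophile enters at the distal carbon and the charge builds next to the oxygen, while the hydrogen at C8 on the other flank exerts no opposing bias. THF at high temperature in a closed vessel is chosen so that intramolecular acyl transfer outruns protonation of the aryl anion to the simple aryl ester.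

Step 8
Reactants: 15 7-(benzyloxy)-5,6,3',4'-tetramethoxyflavone
Product: 16 7-hydroxy-5,6,3',4'-tetramethoxyflavone
Conditions: H2 (1 atm), 10% Pd/C, EtOAc–MeOH, rt
Reagents that add atoms: none
Why: Hydrogenolysis of the benzyl aryl ether over Pd/C at atmospheric pressure should leave the methyl ethers and the conjugated C2=C3 bond of the chromone untouched, as is routine for benzyl-protected flavones.

Step 9
Reactants: 16 7-hydroxy-5,6,3',4'-tetramethoxyflavone
Product: 17 8-bromo-7-hydroxy-5,6,3',4'-tetramethoxyflavone
Conditions: NBS (1.0 equiv), DMF, 0 °C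
Reagents that add atoms: N-bromosuccinimide, O=C1CCC(=O)N1Br
Why: Electrophilic aromatic bromination should occur at C8, which is ortho to the free 7-hydroxyl, para to the C5 methoxy group and the only unsubstituted carbon of ring A, whereas C3 and ring B are less reactive than this phenol ring.

Step 10
Reactants: 17 8-bromo-7-hydroxy-5,6,3',4'-tetramethoxyflavone
Product: 18 7-hydroxy-5,6,8,3',4'-pentamethoxyflavone (target)
Conditions: NaOMe (excess), CuBr (20 mol %), MeOH–DMF, 110 °C; aq. HCl work-up
Reagents that add atoms: sodium methoxide, [Na+].[O-]C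
Why: Ullmann-type copper-catalysed methanolysis of the aryl bromide, the usual way to turn 8-bromoflavones into 8-methoxyflavones, should replace bromine by methoxy, and because C5 carries a methyl ether any reversible opening of the pyranone by methoxide can only reclose to the same flavone.

**Compound list**

1 | 2,3-dimethoxyphenol | COc1cccc(O)c1OC | starting material
2 | 2,3-dimethoxy-1,4-benzoquinone | COC1=C(OC)C(=O)C=CC1=O | intermediate
3 | 2,3-dimethoxybenzene-1,4-diol | COc1c(O)ccc(O)c1OC | intermediate
4 | benzyl bromide | BrCc1ccccc1 | starting material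
5 | 4-(benzyloxy)-2,3-dimethoxyphenol | COc1c(O)ccc(OCc2ccccc2)c1OC | intermediate
6 | 4-(benzyloxy)-6-bromo-2,3-dimethoxyphenol | COc1c(O)c(Br)cc(OCc2ccccc2)c1OC | intermediate
7 | [4-(benzyloxy)-6-bromo-2,3-dimethoxyphenoxy]trimethylsilane | COc1c(O[Si](C)(C)C)c(Br)cc(OCc2ccccc2)c1OC | intermediate (not isolated)
8 | lithium 4-(benzyloxy)-2,3-dimethoxy-6-(trimethylsilyl)phenoxide | [Li+].COc1c([O-])c([Si](C)(C)C)cc(OCc2ccccc2)c1OC | intermediate (not isolated)
9 | 4-(benzyloxy)-2,3-dimethoxy-6-(trimethylsilyl)phenyl trifluoromethanesulfonate | COc1c(OC)c(OCc2ccccc2)cc([Si](C)(C)C)c1OS(=O)(=O)C(F)(F)F | intermediate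
10 | 4-ethynyl-1,2-dimethoxybenzene | C#Cc1ccc(OC)c(OC)c1 | starting material
11 | lithium (3,4-dimethoxyphenyl)acetylide | [Li+].[C-]#Cc1ccc(OC)c(OC)c1 | intermediate (not isolated)
12 | 3-(3,4-dimethoxyphenyl)propiolic acid | COc1ccc(C#CC(=O)O)cc1OC | intermediate
13 | 5-(benzyloxy)-3,4-dimethoxybenzyne (1,2-didehydrobenzene) | COC1=C(OC)C(OCc2ccccc2)=CC#C1 | intermediate (not isolated)
14 | cesium 5-(benzyloxy)-2-[3-(3,4-dimethoxyphenyl)propioloyl]-3,4-dimethoxyphenoxide | [Cs+].COc1ccc(C#CC(=O)c2c([O-])cc(OCc3ccccc3)c(OC)c2OC)cc1OC | intermediate (not isolated)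
15 | 7-(benzyloxy)-5,6,3',4'-tetramethoxyflavone | COc1ccc(-c2cc(=O)c3c(OC)c(OC)c(OCc4ccccc4)cc3o2)cc1OC | intermediate
16 | 7-hydroxy-5,6,3',4'-tetramethoxyflavone | COc1ccc(-c2cc(=O)c3c(OC)c(OC)c(O)cc3o2)cc1OC | intermediate
17 | 8-bromo-7-hydroxy-5,6,3',4'-tetramethoxyflavone | COc1ccc(-c2cc(=O)c3c(OC)c(OC)c(O)c(Br)c3o2)cc1OC | intermediate
18 | 7-hydroxy-5,6,8,3',4'-pentamethoxyflavone | COc1ccc(-c2cc(=O)c3c(OC)c(OC)c(O)c(OC)c3o2)cc1OC | target

**Step count**

Total: 10 steps. Longest linear sequence: 9 steps (steps 1–5 and 7–10, from 2,3-dimethoxyphenol); step 6 is a one-step side branch.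

**Steps most likely to fail**

Step 7. The propiolate may be lost by protodecarboxylation at 125 °C or by conjugate addition of fluoride or carboxylate to its triple bond before insertion. The aryl anion may also be protonated before the acyl shift, and the ynone phenoxide may close in the 5-exo sense to an aurone. The fallback runs the same aryne C–O insertion one oxidation level lower. It sets out from 9, which with commercial (E)-3,4-dimethoxycinnamic acid and CsF in THF at 125 °C should give (E)-1-[4-(benzyloxy)-6-hydroxy-2,3-dimethoxyphenyl]-3-(3,4-dimethoxyphenyl)prop-2-en-1-one F1. F1 should close in the same flask by oxa-Michael addition to racemic 7-(benzyloxy)-5,6,3',4'-tetramethoxyflavanone F2. Dehydrogenation of F2, together with any unclosed F1, with catalytic I2 in DMSO at 120 °C comes back to the route at 15. The alkenoic acid does not decarboxylate and cannot give an aurone.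

Step 4. Bromine may enter ortho to the benzyloxy group instead of ortho to the hydroxyl, and the hydroquinone monoether may be oxidised with loss of the benzyl group back towards quinone 2. The fallback replaces electrophilic substitution by directed ortho-metalation and bypasses 6. It sets out from 5, which with isopropyl isocyanate and catalytic Et3N in CH2Cl2 should give 4-(benzyloxy)-2,3-dimethoxyphenyl N-isopropylcarbamate F3. N-Silylation in situ (TMSOTf, TMEDA, Et2O), lithiation with n-BuLi/TMEDA at −78 °C at the only position ortho to the carbamate, quench with TMSCl and aqueous work-up should give 4-(benzyloxy)-2,3-dimethoxy-6-(trimethylsilyl)phenyl N-isopropylcarbamate F4. Cleavage of the carbamate with DBU and Et2NH in MeCN at 40 °C, followed by PhNTf2 in the same flask, comes back to the route at 9.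

Step 10. The 7-phenoxide makes the C8–Br bond electron-rich, so copper insertion may be slow and hydrodebromination back to 16 or methoxide attack at C2 with degradation of the opened pyranone may take over. The fallback does the C–O coupling on a neutral, protected substrate with palladium. It sets out from 17, which with benzyl bromide and K2CO3 in DMF should give 7-(benzyloxy)-8-bromo-5,6,3',4'-tetramethoxyflavone F5. Coupling with methanol (Pd2(dba)3, tBuBrettPhos, Cs2CO3, MeOH–toluene, 80 °C) should give 7-(benzyloxy)-5,6,8,3',4'-pentamethoxyflavone F6. Hydrogenolysis (H2, 10% Pd/C, EtOAc–MeOH, rt) comes back to the route at 18.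

**Further compounds**

F1 | step 7 | (E)-1-[4-(benzyloxy)-6-hydroxy-2,3-dimethoxyphenyl]-3-(3,4-dimethoxyphenyl)prop-2-en-1-one | COc1ccc(/C=C/C(=O)c2c(O)cc(OCc3ccccc3)c(OC)c2OC)cc1OC
F2 | step 7 | 7-(benzyloxy)-5,6,3',4'-tetramethoxyflavanone (racemic) | COc1ccc(C2CC(=O)c3c(OC)c(OC)c(OCc4ccccc4)cc3O2)cc1OC
F3 | step 4 | 4-(benzyloxy)-2,3-dimethoxyphenyl N-isopropylcarbamate | COc1c(OC(=O)NC(C)C)ccc(OCc2ccccc2)c1OC
F4 | step 4 | 4-(benzyloxy)-2,3-dimethoxy-6-(trimethylsilyl)phenyl N-isopropylcarbamate | COc1c(OC(=O)NC(C)C)c([Si](C)(C)C)cc(OCc2ccccc2)c1OC
F5 | step 10 | 7-(benzyloxy)-8-bromo-5,6,3',4'-tetramethoxyflavone | COc1ccc(-c2cc(=O)c3c(OC)c(OC)c(OCc4ccccc4)c(Br)c3o2)cc1OC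
F6 | step 10 | 7-(benzyloxy)-5,6,8,3',4'-pentamethoxyflavone | COc1ccc(-c2cc(=O)c3c(OC)c(OC)c(OCc4ccccc4)c(OC)c3o2)cc1OC
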